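**Plan**
- Retrosynthesis: the C5 carbinol goes back to the C5 ketone of a 7,8-dihydrochromene-4,5-dione. The C8–C8a bond of the carbocycle is then cut and C6–C7–C8 are folded into a cyclopropane on the C5 carbonyl, giving a 5-(cyclopropanecarbonyl)-4-pyranone. The pyranone is cut at C2–C3 and O1–C8a (enaminone anion + acid chloride) and at C4a–C8a (amide acetal). The side chain is cut at C11'–C12' (acetylide alkylation).
- Forward order: side-chain acid (alkylation, semihydrogenation, acid chloride), then the γ-pyrone ring (step 5), then the carbocycle (step 6), then the carbinol (step 7).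
- Enabling feature: in the cyclization precursor the pyranone carbon next to the ring oxygen (the later C8a) still bears H and is the β-carbon of the enone C4=O/C4a=C8a, and C4a carries the acyl carbon C5. One-electron opening of the cyclopropane on C5 frees a radical at C8, three atoms from C5 and in 6-endo reach of C8a. Regaining the γ-pyrone π-system by loss of the C8a hydrogen drives the closure.
- The cyclopropane is a temporary ring: it keeps the acyl side non-enolizable during the pyranone synthesis and is consumed in the key step.
- Stereochemistry: the Z-alkene comes from syn-semihydrogenation of the alkyne; the single stereocenter C5 (S) is set last by catalyst-controlled asymmetric transfer hydrogenation.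

Key step: step 6

Remark: core atoms are numbered as in 4H-chromen-4-one (O1, C2 … C8a). Compounds 7 and 8 are push–pull enaminones whose C=C geometry equilibrates freely, so their SMILES carry no descriptor for that bond.

**Step 1**
Reactants: 1 hex-1-yne; 2 12-bromododecanoic acid
Product: 3 octadec-13-ynoic acid
Conditions: 1 (2.5 equiv), n-BuLi (2.5 equiv), THF, −78 to 0 °C; then 2, DMPU, 0 to 25 °C; aq. HCl work-up
Reagents that add atoms: none
Why: Alkylation of a lithium acetylide (SN2 at the primary bromide of the lithium carboxylate of 2, accelerated by the dipolar cosolvent) should join the C6 and C12 fragments without forming a stereocenter.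

**Step 2**
Reactants: 3 octadec-13-ynoic acid
Product: 4 (13Z)-octadec-13-enoic acid
Conditions: H2 (1 atm), Pd/CaCO3 poisoned with Pb(OAc)2 (Lindlar catalyst), quinoline, EtOAc, 25 °C
Reagents that add atoms: none
Why: Lindlar semihydrogenation delivers both hydrogens to the same face of the alkyne on the poisoned palladium surface, which should set the Z-alkene while quinoline suppresses over-reduction.

**Step 3**
Reactants: 4 (13Z)-octadec-13-enoic acid
Product: 5 (13Z)-octadec-13-enoyl chloride
Conditions: (COCl)2, DMF (cat.), CH2Cl2, 0 to 25 °C; concentrated and used crude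
Reagents that add atoms: oxalyl chloride, ClC(=O)C(=O)Cl
Why: Acid chloride formation through the Vilsmeier-type chloroiminium from DMF and oxalyl chloride runs under conditions that leave the Z-alkene untouched.

**Step 4**
Reactants: 6 1-cyclopropylbutane-1,3-dione
Product: 7 1-cyclopropyl-2-[(dimethylamino)methylidene]butane-1,3-dione
Conditions: Me2NCH(OMe)2 (1.2 equiv), toluene, 25 to 60 °C
Reagents that add atoms: N,N-dimethylformamide dimethyl acetal, COC(OC)N(C)C
Why: Aminomethylenation of an active methylene compound with an amide acetal should occur at the C2 methylene between the two carbonyls, the only doubly activated position, and introduces the carbon that becomes C8a.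

**Step 5**
Reactants: 7 1-cyclopropyl-2-[(dimethylamino)methylidene]butane-1,3-dione; 5 (13Z)-octadec-13-enoyl chloride
Product: 9 5-(cyclopropanecarbonyl)-2-[(12Z)-heptadec-12-en-1-yl]-4H-pyran-4-one, via triketone enaminone 8 (not isolated)
Conditions: LiN(SiMe3)2 (2.2 equiv), THF, −78 °C; 5, −78 to 0 °C; then CF3CO2H, CH2Cl2, 25 °C
Reagents that add atoms: none
Why: Acylation of an enaminone anion followed by acid-induced cyclization (γ-pyrone synthesis from 2-aminomethylene-1,3-dicarbonyl compounds): LiN(SiMe3)2 should deprotonate the acetyl CH3 of 7, the only enolizable site because the cyclopropyl C–H is not acidic, C-acylation by 5 gives 8, and under acid its enol oxygen adds 6-endo to the aminomethylene carbon with loss of dimethylamine, which places the acyl group at C5 and leaves C6–H free without any regiochemical choice.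

**Step 6**
Reactants: 9 5-(cyclopropanecarbonyl)-2-[(12Z)-heptadec-12-en-1-yl]-4H-pyran-4-one
Product: 10 2-[(12Z)-heptadec-12-en-1-yl]-7,8-dihydro-4H-chromene-4,5(6H)-dione
Conditions: Cp2TiCl2 (10 mol%), Zn dust (10 mol%), 2,4,6-collidine hydrochloride (20 mol%), THF, 60 °C
Reagents that add atoms: none
Why: Proposed new method: in this radical ring-opening/cyclization/rearomatization cascade (a cycloisomerization), Cp2TiCl, held in a chelate by the C4 and acyl carbonyl oxygens of 9, should transfer one electron to the acyl carbon, whereupon the cyclopropane opens reversibly to a titanium enolate with a primary radical at the carbon that becomes C8; this radical adds to the C6–H carbon of the pyranone (the later C8a, β-carbon of the enone), and collidinium/collidine then carry the proton from C8a to the enolate carbon C6 of the new ring while the electron returns to tetravalent titanium, so that 9 is isomerized to 10 with no net redox change. The closest known reaction types are the radical redox-relay [3+2] cycloadditions of cyclopropyl ketones catalyzed by trivalent titanium (same ring opening), the titanocene-catalyzed atom-economical radical arylation of epoxides (same rearomatizing proton and electron return, mediated by collidine hydrochloride) and the oxidative ring expansion of 1-arylcyclobutanols to 1-tetralones (same closure of a γ-keto alkyl radical onto the neighboring π-ring). The cyclohexanone ring closes in the 6-endo-trig mode. No stereocenter is formed, since 10 has none, and the Z-alkene is not touched. The step needs 6-endo attack at C8a instead of 5-exo attack at C4a, secured because the nucleophilic alkyl radical is polarity-matched with the β-carbon whereas C4a is fully substituted, and it needs the enolate geometry with C7 cis to the pyranone, which the reversible ring opening should supply under Curtin–Hammett control. Reduction of the radical intermediates is held back by using zinc and titanium only in catalytic amounts.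

**Step 7**
Reactants: 10 2-[(12Z)-heptadec-12-en-1-yl]-7,8-dihydro-4H-chromene-4,5(6H)-dione
Product: 11 (5S)-2-[(12Z)-heptadec-12-en-1-yl]-5-hydroxy-5,6,7,8-tetrahydro-4H-chromen-4-one
Conditions: RuCl[(S,S)-TsDPEN](p-cymene) (2 mol%), HCO2H/Et3N (5:2), CH2Cl2, 25 °C
Reagents that add atoms: none
Why: Noyori–Ikariya asymmetric transfer hydrogenation: the (S,S)-TsDPEN ruthenium hydride should deliver hydride to the Re face of the C5 ketone (the pyranone ring taking the place of the aryl group of an aryl alkyl ketone such as 1-tetralone), which sets C5 as S under catalyst control, while the γ-pyrone carbonyl (a doubly vinylogous ester) and the isolated Z-alkene are not reduced.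

**Compound list**
1 | hex-1-yne | CCCCC#C | starting material
2 | 12-bromododecanoic acid | OC(=O)CCCCCCCCCCCBr | starting material
3 | octadec-13-ynoic acid | CCCCC#CCCCCCCCCCCCC(=O)O | intermediate
4 | (13Z)-octadec-13-enoic acid | CCCC/C=C\CCCCCCCCCCCC(=O)O | intermediate
5 | (13Z)-octadec-13-enoyl chloride | CCCC/C=C\CCCCCCCCCCCC(=O)Cl | intermediate
6 | 1-cyclopropylbutane-1,3-dione | CC(=O)CC(=O)C1CC1 | starting material
7 | 1-cyclopropyl-2-[(dimethylamino)methylidene]butane-1,3-dione | CC(=O)C(=CN(C)C)C(=O)C1CC1 | intermediate
8 | (17Z)-1-cyclopropyl-2-[(dimethylamino)methylidene]docos-17-ene-1,3,5-trione (not isolated) | CCCC/C=C\CCCCCCCCCCCC(=O)CC(=O)C(=CN(C)C)C(=O)C1CC1 | intermediate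
9 | 5-(cyclopropanecarbonyl)-2-[(12Z)-heptadec-12-en-1-yl]-4H-pyran-4-one | CCCC/C=C\CCCCCCCCCCCc1cc(=O)c(C(=O)C2CC2)co1 | intermediate
10 | 2-[(12Z)-heptadec-12-en-1-yl]-7,8-dihydro-4H-chromene-4,5(6H)-dione | CCCC/C=C\CCCCCCCCCCCc1cc(=O)c2c(o1)CCCC2=O | intermediate
11 | (5S)-2-[(12Z)-heptadec-12-en-1-yl]-5-hydroxy-5,6,7,8-tetrahydro-4H-chromen-4-one | CCCC/C=C\CCCCCCCCCCCc1cc(=O)c2c(o1)CCC[C@@H]2O | target

Total step count: 7. Longest linear sequence: 6 steps (steps 1, 2, 3, 5, 6, 7).

**Steps most likely to fail**

Step 6. The titanium cycle may stall, or the ring-opened radical may be reduced before it closes, so that ring-opened or over-reduced material forms instead of the isomerized product. The fallback divides the closure into three operations of known type and sets out from 9. Me3SiCl/NaI in MeCN at 0 °C, followed by aqueous work-up, should open the cyclopropyl ketone to the γ-iodoketone 2-[(12Z)-heptadec-12-en-1-yl]-5-(4-iodobutanoyl)-4H-pyran-4-one F1. (Me3Si)3SiH/AIBN in toluene at 80 °C under slow addition should close the same C8–C8a bond by 6-endo radical cyclization and give 2-[(12Z)-heptadec-12-en-1-yl]-6,7,8,8a-tetrahydro-4H-chromene-4,5(4aH)-dione F2 as a mixture of ring-fusion isomers and enol forms. DDQ in 1,4-dioxane at 25 °C should dehydrogenate F2 across C4a–C8a, and the route is rejoined at 10.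

Step 5. O-acylation of the enaminone anion, or ketene formation from the enolizable acid chloride, may compete with C-acylation. The fallback assembles the pyranone by an acylketene hetero-Diels–Alder reaction and sets out from 5. Meldrum's acid and pyridine in CH2Cl2 at 0 °C should give 5-[(13Z)-octadec-13-enoyl]-2,2-dimethyl-1,3-dioxane-4,6-dione F3. Separately, cyclopropyl methyl ketone and N,N-dimethylformamide dimethyl acetal should give (2E)-1-cyclopropyl-3-(dimethylamino)prop-2-en-1-one F4. Heating F3 with F4 in toluene at 110 °C should release the acylketene (15Z)-3-oxoicosa-1,15-dien-1-one F5, which adds in a [4+2] sense across the enamine C=C bond of F4 to the aminal 3-(cyclopropanecarbonyl)-2-(dimethylamino)-6-[(12Z)-heptadec-12-en-1-yl]-2,3-dihydro-4H-pyran-4-one F6. Loss of dimethylamine from F6, completed with CF3CO2H if needed, returns the route to 9.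

Step 7. Facial selectivity may be poor, or hydride transfer to the vinylogous ester carbonyl may be slow. The fallback obtains the stereocenter by resolution instead of asymmetric catalysis and sets out from 10. Luche reduction (NaBH4, CeCl3·7H2O, MeOH, −20 °C) should give racemic 2-[(12Z)-heptadec-12-en-1-yl]-5-hydroxy-5,6,7,8-tetrahydro-4H-chromen-4-one F7. Immobilized Candida antarctica lipase B with vinyl acetate in MTBE should acylate the (5R)-enantiomer to (5R)-2-[(12Z)-heptadec-12-en-1-yl]-4-oxo-5,6,7,8-tetrahydro-4H-chromen-5-yl acetate F8 and leave the (5S)-alcohol, which is 11.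

**Further compounds**
F1 | step 6 | 2-[(12Z)-heptadec-12-en-1-yl]-5-(4-iodobutanoyl)-4H-pyran-4-one | CCCC/C=C\CCCCCCCCCCCc1cc(=O)c(C(=O)CCCI)co1
F2 | step 6 | 2-[(12Z)-heptadec-12-en-1-yl]-6,7,8,8a-tetrahydro-4H-chromene-4,5(4aH)-dione | CCCC/C=C\CCCCCCCCCCCC1=CC(=O)C2C(=O)CCCC2O1
F3 | step 5 | 5-[(13Z)-octadec-13-enoyl]-2,2-dimethyl-1,3-dioxane-4,6-dione | CCCC/C=C\CCCCCCCCCCCC(=O)C1C(=O)OC(C)(C)OC1=O
F4 | step 5 | (2E)-1-cyclopropyl-3-(dimethylamino)prop-2-en-1-one | CN(C)/C=C/C(=O)C1CC1
F5 | step 5 | (15Z)-3-oxoicosa-1,15-dien-1-one | CCCC/C=C\CCCCCCCCCCCC(=O)C=C=O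
F6 | step 5 | 3-(cyclopropanecarbonyl)-2-(dimethylamino)-6-[(12Z)-heptadec-12-en-1-yl]-2,3-dihydro-4H-pyran-4-one | CCCC/C=C\CCCCCCCCCCCC1=CC(=O)C(C(=O)C2CC2)C(N(C)C)O1
F7 | step 7 | 2-[(12Z)-heptadec-12-en-1-yl]-5-hydroxy-5,6,7,8-tetrahydro-4H-chromen-4-one (racemic) | CCCC/C=C\CCCCCCCCCCCc1cc(=O)c2c(o1)CCCC2O
F8 | step 7 | (5R)-2-[(12Z)-heptadec-12-en-1-yl]-4-oxo-5,6,7,8-tetrahydro-4H-chromen-5-yl acetate | CCCC/C=C\CCCCCCCCCCCc1cc(=O)c2c(o1)CCC[C@H]2OC(C)=O
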